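**Retrosynthetic overview**
1. Target 12 comes from (S)-bis-TBS flavanone 11 by buffered desilylation. Compound 11 comes from the racemic enol acetal 9 by an enantioconvergent, chiral-acid-catalysed Petasis–Ferrier-type rearrangement. This exchanges ring oxygen O3 of a temporary 1,3-dioxine for the exocyclic CH2. It makes the only C–C bond between the two halves (C2–C3), unveils the C4 ketone, closes ring C (O1–C2–C3–C4–C4a–C8a) and sets C2.
2. Enabling feature: ring C is a β-aryloxy ketone. C2 lies between O1 and the p-alkoxyphenyl ring B, so it forms a doubly stabilised oxocarbenium ion. C3–C4 is an aryl ketone enol held ortho to O1 on ring A (C4a/C8a). The two ortho OH groups of the phloroglucinol ring A are equivalent, so no regiochemical question arises.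
3. Compound 9 comes from benzodioxinone 8 (Petasis methylenation), 8 from 7 (TBS protection), and 7 from the acetal union of 2,4,6-trihydroxybenzoic acid 4 with aldehyde 3. Aldehyde 3 comes from 4-hydroxybenzaldehyde 1 and geranyl bromide 2. Compound 9 holds only C–O links between the halves and no defined stereocentre.
4. Ring order: rings A and B are bought. The temporary dioxinone ring forms in step 2 and is opened again in step 5, where ring C closes as the last ring of the skeleton.

Key step: step 5

Assumption: the sense of induction of the new step 5 cannot be read from precedent; the two enantiomers of TRIP are equally available, and whichever delivers Si-face closure at C2 in a pilot run is to be taken.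

Step 1
Reactants: 1 4-hydroxybenzaldehyde; 2 geranyl bromide
Product: 3 4-(geranyloxy)benzaldehyde
Conditions: K2CO3, DMF, rt
Reagents that add atoms: none
Why: Williamson ether synthesis, in which the only phenoxide present displaces the primary allylic bromide by SN2 and leaves the E-alkene geometry untouched.

Step 2
Reactants: 4 2,4,6-trihydroxybenzoic acid; 3 4-(geranyloxy)benzaldehyde
Product: 7 rac-2-[4-(geranyloxy)phenyl]-5,7-dihydroxy-4H-1,3-benzodioxin-4-one, via tetrakis-TMS benzoate 5 (not isolated), via bis-TMS benzodioxinone 6 (not isolated)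
Conditions: (i) HMDS, cat. TMSCl, CH2Cl2, 40 °C, then evaporate; (ii) 3, TMSOTf (10 mol %), 2,6-di-tert-butyl-4-methylpyridine (5 mol %), CH2Cl2, −78 → −40 °C; (iii) pyridine, then MeOH, cat. citric acid, 0 °C
Reagents that add atoms: none
Why: Silyl-modified (Noyori-type) acetalisation as used to make dioxanones from hydroxy acids, in which TMSOTf activates the electron-rich aldehyde at low temperature, the silyl ester and one of the two equivalent ortho silyl ethers close the acylal with loss of hexamethyldisiloxane, the remaining aryl TMS ethers fall off in methanol, and the new acetal centre is racemic and is erased in step 5.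

Step 3
Reactants: 7 rac-2-[4-(geranyloxy)phenyl]-5,7-dihydroxy-4H-1,3-benzodioxin-4-one
Product: 8 rac-5,7-bis(tert-butyldimethylsilyloxy)-2-[4-(geranyloxy)phenyl]-4H-1,3-benzodioxin-4-one
Conditions: TBSCl (3 equiv), imidazole, cat. DMAP, DMF, rt → 40 °C
Reagents that add atoms: tert-butyldimethylsilyl chloride, CC(C)(C)[Si](C)(C)Cl
Why: Standard imidazole-promoted silylation of phenols, needed because free OH groups would protonate the titanium reagent of step 4, while aryl TBS ethers should survive steps 4 and 5 and leave under buffered fluoride.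

Step 4
Reactants: 8 rac-5,7-bis(tert-butyldimethylsilyloxy)-2-[4-(geranyloxy)phenyl]-4H-1,3-benzodioxin-4-one
Product: 9 rac-5,7-bis(tert-butyldimethylsilyloxy)-2-[4-(geranyloxy)phenyl]-4-methylidene-4H-1,3-benzodioxine
Conditions: Cp2TiMe2 (2.5 equiv), toluene, 70 °C, dark; hexane, filtration; basic alumina
Reagents that add atoms: dimethyltitanocene (Petasis reagent), C[Ti](C)(C1C=CC=C1)C1C=CC=C1
Why: Petasis methylenation, in which thermally formed Cp2Ti=CH2 turns lactone and dioxanone carbonyls into exocyclic enol ethers through an oxatitanacyclobutane under neutral conditions that leave the acetal, the silyl ethers and the trisubstituted alkenes alone.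

Step 5
Reactants: 9 rac-5,7-bis(tert-butyldimethylsilyloxy)-2-[4-(geranyloxy)phenyl]-4-methylidene-4H-1,3-benzodioxine
Product: 11 (2S)-5,7-bis(tert-butyldimethylsilyloxy)-2-[4-(geranyloxy)phenyl]-2,3-dihydro-4H-chromen-4-one, via oxocarbenium-enol ion pair 10 (not isolated)
Conditions: the appropriate enantiomer of TRIP [3,3'-bis(2,4,6-triisopropylphenyl)-1,1'-binaphthyl-2,2'-diyl hydrogen phosphate] (10 mol %), 5 Å MS, toluene (0.02 M), −40 → −20 °C; Et3N quench
Reagents that add atoms: none
Why: Proposed new method: the chiral phosphoric acid hydrogen-bonds to and finally protonates the enol-ether oxygen O3 of racemic 9, the C2–O3 bond heterolyses because C2 is stabilised by both O1 and the p-geranyloxyphenyl ring B, and the tethered ion pair 10 (aryl oxocarbenium on C8a, acetophenone enol on C4a, phosphate bridging the enol O–H and the oxocarbenium C2–H) collapses by C3→C2 bond formation, so that O3 leaves the ring as the C4 carbonyl oxygen and the exocyclic CH2 enters it as C3. The closest known reaction types are the Lewis-acid Petasis–Ferrier rearrangement of 4-methylidene-1,3-dioxanes to tetrahydropyran-4-ones and the chiral-phosphoric-acid-catalysed aza-Petasis–Ferrier rearrangement of racemic hemiaminal vinyl ethers, neither of which has been run enantioselectively on a benzo-fused O,O-enol acetal. Ring C closes in a 6-(enolendo)-endo-trig mode through a half-chair with ring B pseudo-equatorial. The acetal stereocentre of 9 is erased on ionisation, since the half turn about C4–C4a that brings C3 to C2 leaves time for the two faces of the cation to equilibrate, and the new (S) centre is set by the 3,3'-aryl pocket of the bound phosphate, which should let the enol reach only the Si face of C2 (O1 > C1' > H), so both enantiomers of 9 converge on one product. The step needs three selectivities: ionisation of the acetal without harm to the geranyl ether, the trisubstituted alkenes and the silyl ethers (secured by the doubly stabilised C2 cation, which allows a weak acid at low temperature), C- over O-recombination (O-return and C-protonation of the methylidene group are reversible in the absence of water, C–C bond formation is not), and intra- over intermolecular attack (ortho tether on ring A, high dilution).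

Step 6
Reactants: 11 (2S)-5,7-bis(tert-butyldimethylsilyloxy)-2-[4-(geranyloxy)phenyl]-2,3-dihydro-4H-chromen-4-one
Product: 12 (2S)-5,7-dihydroxy-2-(4-{[(2E)-3,7-dimethylocta-2,6-dien-1-yl]oxy}phenyl)-2,3-dihydro-4H-chromen-4-one
Conditions: TBAF (2.2 equiv), AcOH (2.4 equiv), THF, 0 °C
Reagents that add atoms: none
Why: Fluoride-induced cleavage of aryl silyl ethers, buffered with acetic acid so that no phenoxide or enolate builds up to start the retro-oxa-Michael ring opening that would racemise C2, with the geranyl ether inert to fluoride.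

**Compound list**
1 | 4-hydroxybenzaldehyde | O=Cc1ccc(O)cc1 | starting material
2 | geranyl bromide, (2E)-1-bromo-3,7-dimethylocta-2,6-diene | CC(C)=CCC/C(C)=C/CBr | starting material
3 | 4-(geranyloxy)benzaldehyde | CC(C)=CCC/C(C)=C/COc1ccc(C=O)cc1 | intermediate
4 | 2,4,6-trihydroxybenzoic acid | OC(=O)c1c(O)cc(O)cc1O | starting material
5 | trimethylsilyl 2,4,6-tris(trimethylsilyloxy)benzoate (not isolated) | C[Si](C)(C)OC(=O)c1c(O[Si](C)(C)C)cc(O[Si](C)(C)C)cc1O[Si](C)(C)C | intermediate
6 | rac-2-[4-(geranyloxy)phenyl]-5,7-bis(trimethylsilyloxy)-4H-1,3-benzodioxin-4-one (not isolated) | CC(C)=CCC/C(C)=C/COc1ccc(C2OC(=O)c3c(O[Si](C)(C)C)cc(O[Si](C)(C)C)cc3O2)cc1 | intermediate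
7 | rac-2-[4-(geranyloxy)phenyl]-5,7-dihydroxy-4H-1,3-benzodioxin-4-one | CC(C)=CCC/C(C)=C/COc1ccc(C2OC(=O)c3c(O)cc(O)cc3O2)cc1 | intermediate
8 | rac-5,7-bis(tert-butyldimethylsilyloxy)-2-[4-(geranyloxy)phenyl]-4H-1,3-benzodioxin-4-one | CC(C)=CCC/C(C)=C/COc1ccc(C2OC(=O)c3c(O[Si](C)(C)C(C)(C)C)cc(O[Si](C)(C)C(C)(C)C)cc3O2)cc1 | intermediate
9 | rac-5,7-bis(tert-butyldimethylsilyloxy)-2-[4-(geranyloxy)phenyl]-4-methylidene-4H-1,3-benzodioxine | CC(C)=CCC/C(C)=C/COc1ccc(C2OC(=C)c3c(O[Si](C)(C)C(C)(C)C)cc(O[Si](C)(C)C(C)(C)C)cc3O2)cc1 | intermediate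
10 | ring-opened aryl oxocarbenium ion carrying the ortho 1-hydroxyvinyl (enol) group, cation drawn, counter-ion is the catalyst phosphate (not isolated) | CC(C)=CCC/C(C)=C/COc1ccc(C=[O+]c2cc(O[Si](C)(C)C(C)(C)C)cc(O[Si](C)(C)C(C)(C)C)c2C(O)=C)cc1 | intermediate
11 | (2S)-5,7-bis(tert-butyldimethylsilyloxy)-2-[4-(geranyloxy)phenyl]-2,3-dihydro-4H-chromen-4-one | CC(C)=CCC/C(C)=C/COc1ccc([C@@H]2CC(=O)c3c(O[Si](C)(C)C(C)(C)C)cc(O[Si](C)(C)C(C)(C)C)cc3O2)cc1 | intermediate
12 | (2S)-5,7-dihydroxy-2-(4-{[(2E)-3,7-dimethylocta-2,6-dien-1-yl]oxy}phenyl)-2,3-dihydro-4H-chromen-4-one | CC(C)=CCC/C(C)=C/COc1ccc([C@@H]2CC(=O)c3c(O)cc(O)cc3O2)cc1 | target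

**Totals**
Total step count: 6. Longest linear sequence: 6 (1 → 3 → 7 → 8 → 9 → 11 → 12).

**Steps most likely to fail**

Step 5 (new method). Loose ion pairing may give poor facial selectivity. Traces of water or intermolecular Friedel–Crafts attack may also divert the cation. The fallback uses known chemistry, sets out from 9 and comes back at 11. The classical Petasis–Ferrier rearrangement with stoichiometric Me2AlCl (CH2Cl2, −78 °C) should give the racemic bis-TBS flavanone F1. A Noyori–Ikariya transfer hydrogenation is then run as a kinetic resolution (RuCl[(R,R)-TsDPEN](p-cymene), HCO2H/Et3N, EtOAc, 0 °C → rt, stopped near half conversion). It should reduce the (R)-ketone to the (2R,4R)-cis-flavan-4-ol F2 and leave the (S)-ketone. After chromatography the (S)-ketone is 11.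

Step 4. The [2+2] addition of the titanium methylidene may be slow at the electron-rich lactone carbonyl flanked by the 5-silyloxy group. Unselective rearrangement may also set in early at 70 °C, or the enol acetal may hydrolyse during purification. The fallback bypasses 9, sets out from 3 and comes back at 11. Commercial 2',4',6'-trihydroxyacetophenone is silylated twice (TBSCl, imidazole, DMF) to the bis-TBS acetophenone F3. Its lithium dianion (LiHMDS, THF, −78 °C) adds to 3 to give the racemic aldol F4. Mitsunobu cyclodehydration (PPh3, DIAD, toluene, 0 °C) closes ring C to the racemic bis-TBS flavanone F1. The transfer-hydrogenation kinetic resolution described above then delivers 11.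

Step 2. The activated aldehyde may hydroxyalkylate the silylated phloroglucinol ring in a Friedel–Crafts reaction. Acid 4 may decarboxylate before it is fully silylated, and the acylal may open during removal of the TMS groups. The fallback activates the aldehyde instead of the acid, sets out from 3 and comes back at 7. Trimethyl orthoformate with cat. PPTS in MeOH converts 3 into the dimethyl acetal F5. This is transacetalised with unsilylated 4 (cat. PPTS, DME, 40 °C, 5 Å MS to take up methanol) under thermodynamic control to give 7.

**Further compounds**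
F1 | step 5 | rac-5,7-bis(tert-butyldimethylsilyloxy)-2-[4-(geranyloxy)phenyl]-2,3-dihydro-4H-chromen-4-one | CC(C)=CCC/C(C)=C/COc1ccc(C2CC(=O)c3c(O[Si](C)(C)C(C)(C)C)cc(O[Si](C)(C)C(C)(C)C)cc3O2)cc1
F2 | step 5 | (2R,4R)-5,7-bis(tert-butyldimethylsilyloxy)-2-[4-(geranyloxy)phenyl]-3,4-dihydro-2H-chromen-4-ol | CC(C)=CCC/C(C)=C/COc1ccc([C@H]2C[C@@H](O)c3c(O[Si](C)(C)C(C)(C)C)cc(O[Si](C)(C)C(C)(C)C)cc3O2)cc1
F3 | step 4 | 1-[2,4-bis(tert-butyldimethylsilyloxy)-6-hydroxyphenyl]ethan-1-one | CC(=O)c1c(O)cc(O[Si](C)(C)C(C)(C)C)cc1O[Si](C)(C)C(C)(C)C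
F4 | step 4 | rac-1-[2,4-bis(tert-butyldimethylsilyloxy)-6-hydroxyphenyl]-3-[4-(geranyloxy)phenyl]-3-hydroxypropan-1-one | CC(C)=CCC/C(C)=C/COc1ccc(C(O)CC(=O)c2c(O)cc(O[Si](C)(C)C(C)(C)C)cc2O[Si](C)(C)C(C)(C)C)cc1
F5 | step 2 | 1-(dimethoxymethyl)-4-(geranyloxy)benzene | CC(C)=CCC/C(C)=C/COc1ccc(C(OC)OC)cc1
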